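In a one-step world, substrate decays to target at a rate set by a reagent level that follows the clock and ignores the substrate charge. That is pseudo-first-order, so every flask converts the same fraction of its charge. I count the lifetimes lived through.

common to all: reagent in the second phase 0.0475 M

|  | substrate | protic impurity | remark | time | volume of the second phase over the first |
|---|---|---|---|---|---|
| Wednesday's | 0.0060 M | 0.038 M | run made earlier |  |  |
| Saturday's | 0.0060 M | 0.050 M | run made earlier |  |  |
| grey | 0.0060 M | 0.0250 M |  | 12 h | 1.0 |
| ochre | 0.015 M | 0.0250 M |  | 12 h | 1.0 |
| amber | 0.050 M | 0.0250 M |  | 12 h | 1.0 |
| teal | 0.15 M | 0.0250 M |  | 12 h | 1.0 |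
| green | 0.50 M | 0.0250 M |  | 12 h | 1.0 |

| run | time / h | target / % | substrate / % |
|---|---|---|---|
| Wednesday's | 0.333 | 0 | 99.4 |
| Wednesday's | 0.500 | 0.7 | 98.1 |
| Wednesday's | 1.00 | 4.4 | 95.7 |
| Wednesday's | 1.50 | 7.5 | 94.2 |
| Wednesday's | 2.50 | 13.0 | 88.3 |
| Wednesday's | 4.00 | 15.9 | 84.5 |
| Saturday's | 0.250 | 1.8 | 98.7 |
| Saturday's | 0.833 | 2.3 | 96.5 |
| Saturday's | 1.33 | 5.6 | 94.5 |
| Saturday's | 2.50 | 12.1 | 89.5 |
| Saturday's | 3.00 | 11.7 | 86.0 |
| Saturday's | 4.00 | 13.4 | 84.8 |

(readings scatter by 1 percentage point)

- percent here means substrate units held: one side product counts as two
- in the second phase: reagent in the second phase; everything else is in the first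
- charges count per volume of the first phase; a concentration in a rate is the amount of a species over the volume of its own phase; every rate counts per litre of the first phase
- what was read earlier has a scatter of 1 percentage point, one standard deviation
- what may be going on: reagent in the reaction phase <-> reagent in the second phase; substrate + reagent in the reaction phase -> target; reagent in the reaction phase + target -> over-reacted product; reagent in the reaction phase + protic impurity -> quenched reagent; substrate + target -> side product; reagent in the reaction phase -> decomposed reagent
- the earlier runs hold the two phases in the same ratio of volumes as the flask asked about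
- "hardly changes" means that all values lie within two and a half points (for a concentration: within two and a half percent of the largest)

- [target] at the end for grey, ochre, amber, teal, green, in this order
- the shape of the row from first to last (falls all the way / rises all the way / hardly changes / rises, then falls / falls, then rises)

Wednesday's substrate reading at 4.00 h gives 0.168, my exposure: the natural log of one over the fraction of substrate left, which counts the first-order lifetimes lived so far. Saturday's reading gives 0.165, with more impurity. In the one-step world, that exposure converts a fraction 15.5% of any charge, so the row rises in proportion to the charge. Grey has less impurity and a longer time, so I take this as a floor for grey.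

The other extreme is a flask where substrate takes every unit of reagent, the limiting reagent. Green's fraction then cannot pass the reagent charge over the substrate charge, 9.50%. So I expect the real row above the first line at grey's charge and under the second line at green's charge.

But the scheme allows substrate + target, a loss whose lifetimes grow with the charge. The sums of target and substrate at 4.00 h are 100% on Wednesday and 98.2% on Saturday, so this loss does not show at that charge. Green holds 83.3 times as much. I commit to a rise at the low end and leave the top open.

The forecast gives 0.0013 M, 0.0031 M, 0.009 M, 0.019 M, 0.03 M: rises all the way. It expects “a rise that saturates, with a wide low-side range at the top”.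

The flask gives 0.00143 M, 0.00315 M, 0.00647 M, 0.00496 M, 1.75 × 10⁻⁴ M: rises, then falls.

    reagent in the reaction phase ⇌ reagent in the second phase, rate k1*([reagent in the reaction phase] - [reagent in the second phase]/K1) per volume of the first phase (partition coefficient = 0.670, kL = 0.624 h⁻¹)
    substrate + reagent in the reaction phase → target (k = 3.68 L mol⁻¹ h⁻¹)
    reagent in the reaction phase + target → over-reacted product (k = 1.54 L mol⁻¹ h⁻¹)
    reagent in the reaction phase + protic impurity → quenched reagent (k = 7.67 L mol⁻¹ h⁻¹)
    substrate + target → side product (k = 1.39 L mol⁻¹ h⁻¹)
    reagent in the reaction phase → decomposed reagent (k = 0.367 h⁻¹)

In grey, target's half-life by substrate + target alone, the other concentrations as charged, is 83 h, long against 12 h; that is 0.100 lifetimes, fewer than Wednesday's exposure 0.168. In green, the same step at the charged substrate counts 8.34 lifetimes in 12 h, far more than 0.168, and at the end green holds 14.2% of its charge as side product against 0.0349% as target.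

The numbers in the tables were generated by integration with constants of no real substance; noise was put on by code.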